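**Strategy.** Ring A (the phenol ring: C1 OH, C2 O-aryl, C3 H, C4–C6 Br) is disconnected into a C3–C6 diene unit and a C1–C2 two-carbon unit. The key step exploits the vicinal C1/C2 dioxygenation that faces the vicinal C4/C5 dibromide. Symmetric 3,4-dibromothiophene 1,1-dioxide supplies C3–C6. The bis(trimethylsilyl) ketene acetal of (2,4-dibromophenoxy)acetic acid, which already carries ring B, supplies C1–C2. In one operation an inverse-demand [4+2] cycloaddition, SO2 extrusion and silanol loss form C1–C6 and C2–C3, close ring A and reveal the phenol. Bromination at C6, ortho to the hydroxyl, finishes the synthesis.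

Key step: step 4

Remark: the target is achiral; the sp3 centres of the transient intermediates 9 and 10 form without control (racemic, endo/exo mixture) and vanish on aromatisation.

**Step 1**
Reactants: 1 3,4-dibromothiophene
Product: 3 3,4-dibromothiophene 1,1-dioxide, via 3,4-dibromothiophene 1-oxide 2 (not isolated)
Conditions: H2O2 (35% aq.), (CF3CO)2O, CH2Cl2, 0 °C to rt
Reagents that add atoms: trifluoroperacetic acid, OOC(=O)C(F)(F)F; hydrogen peroxide, OO
Why: Peracid oxidation of a thiophene at sulfur: CF3CO3H, made in the flask from H2O2 and (CF3CO)2O, is electrophilic enough for the bromine-deactivated sulfur and, in excess, should carry the S-oxide 2 straight on to dioxide 3, which the 3,4-dibromo substitution should protect from rapid self-dimerisation.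

**Step 2**
Reactants: 4 2,4-dibromophenol; 5 bromoacetic acid
Product: 6 (2,4-dibromophenoxy)acetic acid
Conditions: NaOH (2.2 equiv), H2O, 90 °C; then HCl to pH 1
Reagents that add atoms: none
Why: Williamson ether synthesis: the phenoxide of 4 displaces bromide from bromoacetate in an SN2 reaction at a primary carbon, the standard way to aryloxyacetic acids.

**Step 3**
Reactants: 6 (2,4-dibromophenoxy)acetic acid
Product: 8 2-(2,4-dibromophenoxy)-1,1-bis(trimethylsilyloxy)ethene, via trimethylsilyl ester 7 (not isolated)
Conditions: LiN(SiMe3)2 (1.0 equiv), Me3SiCl (1.1 equiv), THF, 0 °C to rt; then Me3SiCl (1.3 equiv), LiN(SiMe3)2 (1.15 equiv), −78 °C to rt; pentane, filtration under Ar, evaporation, used crude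
Reagents that add atoms: chlorotrimethylsilane, C[Si](C)(C)Cl
Why: Silyl ketene acetal formation by ester enolisation and O-silylation: the carboxylate is silylated to ester 7, whose α-CH is removed by LiN(SiMe3)2 (chosen over a lithium dialkylamide because it is too weak to metalate the ring B C–H between the two bromines), and the enolate is trapped on oxygen by Me3SiCl.

**Step 4**
Reactants: 3 3,4-dibromothiophene 1,1-dioxide; 8 2-(2,4-dibromophenoxy)-1,1-bis(trimethylsilyloxy)ethene
Product: 12 4,5-dibromo-2-(2,4-dibromophenoxy)phenol, via bicyclic sulfone cycloadduct 9 (not isolated), via bis(silyloxy)cyclohexadiene 10 (not isolated), via aryl trimethylsilyl ether 11 (not isolated)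
Conditions: 8 (3 equiv), PhMe, 60 to 90 °C, slow addition of 3, Ar stream; then 1 M HCl, THF, rt; NaHCO3 wash
Reagents that add atoms: none
Why: Proposed new method: the electron-poor cyclic diene 3 (LUMO lowered by the sulfone and two bromines) and the electron-rich ketene acetal 8 should combine in an inverse-electron-demand Diels–Alder reaction that forms C2–C3 and C1–C6 and gives the 7-thiabicyclo[2.2.1]hept-2-ene 7,7-dioxide 9; cheletropic extrusion of SO2 then gives cyclohexa-1,3-diene 10, and loss of Me3SiOH across C1–C2 aromatises it to silyl ether 11, which the acidic work-up cleaves to 12. The closest known reaction types are the benzannulations of 3,4-dihalo- and tetrahalothiophene 1,1-dioxides with alkenes and enamines (cycloaddition, SO2 loss, elimination) and the aromatic-ring-forming cycloadditions of ketene acetals with other electron-poor dienes such as 2-pyrones and 1,2,4-triazines; a silyl ketene acetal has not been shown as the partner of a thiophene dioxide. Ring A is closed as a six-membered carbocycle by intermolecular [4+2] cycloaddition, both new bonds joining the two components, not by cyclisation of a tethered chain. The sp3 centres of 9 and 10 are transient and are erased on aromatisation, so no stereocontrol is needed. Regiochemistry cannot arise because diene 3 is symmetric, and in the aromatisation C1 carries no hydrogen, so only silanol can leave and the aryloxy group on C2 stays. The selectivity required is cross-cycloaddition over self-dimerisation of 3 and over open-chain conjugate addition, which slow addition of 3 to an excess of the nucleophilic 8 in a non-polar solvent without Lewis acid should secure.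

**Step 5**
Reactants: 12 4,5-dibromo-2-(2,4-dibromophenoxy)phenol
Product: 13 2,3,4-tribromo-6-(2,4-dibromophenoxy)phenol
Conditions: NBS (1.0 equiv), i-Pr2NH (0.1 equiv), CH2Cl2, 0 °C to rt
Reagents that add atoms: N-bromosuccinimide, O=C1CCC(=O)N1Br
Why: Electrophilic aromatic ortho-bromination of a phenol (amine-catalysed NBS): C6 is the only free position ortho or para to the hydroxyl, whereas C3 and the free ring B position are activated only by the diaryl ether oxygen and deactivated by bromine, so one equivalent should stop at the target.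

**Compound list**
1 | 3,4-dibromothiophene | Brc1cscc1Br | starting material
2 | 3,4-dibromothiophene 1-oxide | O=S1C=C(Br)C(Br)=C1 | intermediate
3 | 3,4-dibromothiophene 1,1-dioxide | O=S1(=O)C=C(Br)C(Br)=C1 | intermediate
4 | 2,4-dibromophenol | Oc1ccc(Br)cc1Br | starting material
5 | bromoacetic acid | OC(=O)CBr | starting material
6 | (2,4-dibromophenoxy)acetic acid | OC(=O)COc1ccc(Br)cc1Br | intermediate
7 | trimethylsilyl (2,4-dibromophenoxy)acetate | C[Si](C)(C)OC(=O)COc1ccc(Br)cc1Br | intermediate
8 | 2-(2,4-dibromophenoxy)-1,1-bis(trimethylsilyloxy)ethene | C[Si](C)(C)OC(O[Si](C)(C)C)=COc1ccc(Br)cc1Br | intermediate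
9 | 2,3-dibromo-6-(2,4-dibromophenoxy)-5,5-bis(trimethylsilyloxy)-7-thiabicyclo[2.2.1]hept-2-ene 7,7-dioxide (racemic, endo/exo not defined) | O=S1(=O)C2C(Br)=C(Br)C1C(O[Si](C)(C)C)(O[Si](C)(C)C)C2Oc1ccc(Br)cc1Br | intermediate
10 | 2,3-dibromo-6-(2,4-dibromophenoxy)-5,5-bis(trimethylsilyloxy)cyclohexa-1,3-diene (racemic) | C[Si](C)(C)OC1(O[Si](C)(C)C)C=C(Br)C(Br)=CC1Oc1ccc(Br)cc1Br | intermediate
11 | [4,5-dibromo-2-(2,4-dibromophenoxy)phenoxy]trimethylsilane | C[Si](C)(C)Oc1cc(Br)c(Br)cc1Oc1ccc(Br)cc1Br | intermediate
12 | 4,5-dibromo-2-(2,4-dibromophenoxy)phenol | Oc1cc(Br)c(Br)cc1Oc1ccc(Br)cc1Br | intermediate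
13 | 2,3,4-tribromo-6-(2,4-dibromophenoxy)phenol | Oc1c(Oc2ccc(Br)cc2Br)cc(Br)c(Br)c1Br | target

**Total step count:** 5 steps.
**Longest linear sequence:** 4 steps (steps 2, 3, 4, 5); step 1 is a one-step branch that joins at step 4.

**Steps most likely to fail**

1. Step 4. Self-dimerisation of the thiophene dioxide, or a stepwise conjugate addition with silyl transfer that stops at an open-chain adduct, may outrun ring closure. The fallback uses known diaryl ether chemistry, sets out from 4 and returns at 12. Chan–Lam O-arylation of 4 with 2-methoxyphenylboronic acid (Cu(OAc)2, pyridine, 4 Å sieves, CH2Cl2, air) should give 2,4-dibromo-1-(2-methoxyphenoxy)benzene F1. Br2 (2 equiv, AcOH, rt) should brominate the more electron-rich anisole ring para to the methoxy group and then para to the aryloxy group, giving 1,2-dibromo-4-(2,4-dibromophenoxy)-5-methoxybenzene F2. BBr3 (CH2Cl2, −78 °C to rt) then cleaves the methyl ether to 12, which enters step 5.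

2. Step 3. Enolisation of the silyl ester may be incomplete, with the amide attacking silicon instead, or the bis-silyl ketene acetal may be lost to protonolysis during isolation. The fallback changes the dienophile, sets out from 6 and returns at 12. Fischer esterification (MeOH, cat. H2SO4, reflux) gives methyl (2,4-dibromophenoxy)acetate F3. Enolisation and silylation (LiN(SiMe3)2, Me3SiCl, THF, −78 °C) give the distillable mixed acetal 2-(2,4-dibromophenoxy)-1-methoxy-1-(trimethylsilyloxy)ethene F4. Heating F4 with 3 as in step 4 should lead through 2,3-dibromo-6-(2,4-dibromophenoxy)-5-methoxy-5-(trimethylsilyloxy)-7-thiabicyclo[2.2.1]hept-2-ene 7,7-dioxide F5 and, after SO2 loss, 2,3-dibromo-6-(2,4-dibromophenoxy)-5-methoxy-5-(trimethylsilyloxy)cyclohexa-1,3-diene F6. F6 aromatises either by loss of Me3SiOH to 1,2-dibromo-4-(2,4-dibromophenoxy)-5-methoxybenzene F2 or by loss of MeOH to silyl ether 11. Without separation, BBr3 (CH2Cl2) followed by aqueous work-up converts the mixture into 12.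

3. Step 1. Slow S-oxidation of the deactivated thiophene may let the transient S-oxide or the dioxide be consumed by self-cycloaddition or over-oxidation. The fallback activates and blocks the ring first, sets out from 1 and returns at 3. Double α-lithiation with in situ silylation (LiN(i-Pr)2, Me3SiCl, THF, −78 °C) gives 3,4-dibromo-2,5-bis(trimethylsilyl)thiophene F7. The silyl groups make sulfur more electron-rich and block both α-positions, so mCPBA (CH2Cl2, rt) should give the storable 3,4-dibromo-2,5-bis(trimethylsilyl)thiophene 1,1-dioxide F8. Buffered fluoride (Bu4NF, AcOH, THF, 0 °C) removes both silyl groups by protodesilylation just before use and returns 3.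

**Further compounds**
F1 | step 4 | 2,4-dibromo-1-(2-methoxyphenoxy)benzene | COc1ccccc1Oc1ccc(Br)cc1Br
F2 | step 4 | 1,2-dibromo-4-(2,4-dibromophenoxy)-5-methoxybenzene | COc1cc(Br)c(Br)cc1Oc1ccc(Br)cc1Br
F3 | step 3 | methyl (2,4-dibromophenoxy)acetate | COC(=O)COc1ccc(Br)cc1Br
F4 | step 3 | 2-(2,4-dibromophenoxy)-1-methoxy-1-(trimethylsilyloxy)ethene (E/Z mixture) | COC(O[Si](C)(C)C)=COc1ccc(Br)cc1Br
F5 | step 3 | 2,3-dibromo-6-(2,4-dibromophenoxy)-5-methoxy-5-(trimethylsilyloxy)-7-thiabicyclo[2.2.1]hept-2-ene 7,7-dioxide (racemic, configuration not defined) | O=S1(=O)C2C(Br)=C(Br)C1C(OC)(O[Si](C)(C)C)C2Oc1ccc(Br)cc1Br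
F6 | step 3 | 2,3-dibromo-6-(2,4-dibromophenoxy)-5-methoxy-5-(trimethylsilyloxy)cyclohexa-1,3-diene (racemic, configuration not defined) | COC1(O[Si](C)(C)C)C=C(Br)C(Br)=CC1Oc1ccc(Br)cc1Br
F7 | step 1 | 3,4-dibromo-2,5-bis(trimethylsilyl)thiophene | C[Si](C)(C)c1sc([Si](C)(C)C)c(Br)c1Br
F8 | step 1 | 3,4-dibromo-2,5-bis(trimethylsilyl)thiophene 1,1-dioxide | C[Si](C)(C)C1=C(Br)C(Br)=C([Si](C)(C)C)S1(=O)=O
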